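**Retrosynthetic overview**
1. Ambrein is two C15 halves joined tail to tail. The central CH2–CH2 bond (C11''–C1) is made by a photochemical Ni-catalysed coupling of a hindered primary iodide (bicyclic, 10) with an (E)-γ-monocyclofarnesyl carbonate (8).
2. Both halves come from (+)-sclareolide, which supplies all five stereocentres. The bicyclic half keeps its decalin. The monocyclic half is made by opening ring B, a Norrish II cleavage of the C9–C10 bond of the 8α-hydroxydrimane-11-al (4) that gives the exocyclic methylene and the ring-A stereocentre.
3. Aldol dehydration then sets the trisubstituted (E)-alkene.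
4. Ring order: both decalin rings pre-exist in sclareolide; the cyclohexane with the exocyclic methylene is released from ring B by photofragmentation; no ring is built.

**Assumptions:** (+)-sclareolide of natural configuration is commercial and cheap. The thermodynamic E:Z ratio of enal 6 is about 4:1, and the isomers are separable on AgNO3-silica.

---

**Step 1**
Reactants: 1 (+)-sclareolide
Product: 2 11-hydroxysclareolide (C11 epimer mixture)
Conditions: LDA, THF, –78 °C; then 2-(phenylsulfonyl)-3-phenyloxaziridine, –78 → 0 °C
Reagents that add atoms: 2-(phenylsulfonyl)-3-phenyloxaziridine (racemic), O=S(=O)(c1ccccc1)N1OC1c1ccccc1 (delivers the OH oxygen)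
Why: Lactone enolate α-hydroxylation (Davis oxidation); the new C11 centre is unselective but is destroyed in step 3, and the decalin centres are untouched.

**Step 2**
Reactants: 2
Product: 3 (8α,11,12-triol, 13,14,15,16-tetranorlabdane series)
Conditions: LiAlH4, THF, 0 °C → reflux
Reagents that add atoms: none
Why: Hydride reduction of the lactone to a 1,2-diol plus the tertiary alcohol; no stereocentre is changed.

**Step 3**
Reactants: 3
Product: 4 (8α-hydroxydrimane-11-al; CH2O is lost)
Conditions: NaIO4, THF/H2O 3:1, NaHCO3, 0 °C → rt; use the crude product at once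
Reagents that add atoms: none
Why: Malaprade cleavage of the vicinal C11/C12 diol only; the tertiary 8-OH is not vicinal and survives, and buffering avoids retro-aldol or dehydration of the β-hydroxy aldehyde.

**Step 4**
Reactants: 4
Product: 5 (ring-B-opened β-hydroxy aldehyde with an exocyclic methylene on the new cyclohexane)
Conditions: hν (medium-pressure Hg lamp, Pyrex, λ > 290 nm), degassed benzene (0.02 M), 15 °C, flow, ≤60% conversion per pass with recycle of recovered 4
Reagents that add atoms: none
Why: Proposed new method: the n,π* aldehyde C11=O sits gauche to the axial C20 methyl, so it abstracts a γ-H (six-membered transition state), and the resulting 1,4-biradical (C11 hydroxyalkyl / C20 primary radical) fragments the C9–C10 σ-bond to give the C10=C20 exocyclic methylene and the C9=C11 enol, which ketonises to 5; the closest known reaction is Norrish type II fragmentation (as in 11-oxosteroid photochemistry), here used to open ring B of a drimane, and the ring-A stereocentre (old C5) is untouched.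

**Step 5**
Reactants: 5
Product: 6 ((E)-γ-monocyclofarnesal)
Conditions: piperidinium acetate (10 mol %), benzene, 4 Å MS, 60 °C; separate E from Z (about 4:1) on AgNO3-silica
Reagents that add atoms: none
Why: Amine-catalysed E1cB aldol dehydration removes the tertiary 8-OH toward the enal, and the E enal is thermodynamically preferred, which sets the trisubstituted alkene geometry; the mild conditions avoid acid-induced migration of the exocyclic methylene.

**Step 6**
Reactants: 6
Product: 7 ((E)-γ-monocyclofarnesol)
Conditions: NaBH4, CeCl3·7H2O, MeOH, 0 °C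
Reagents that add atoms: none
Why: Luche 1,2-reduction of the enal; the alkenes and the stereocentre are unaffected.

**Step 7**
Reactants: 7
Product: 8 (methyl (E)-γ-monocyclofarnesyl carbonate)
Conditions: ClCO2Me, pyridine, DMAP (cat.), CH2Cl2, 0 °C
Reagents that add atoms: methyl chloroformate, COC(=O)Cl (adds the CO2Me carbonate group)
Why: Acylation of the primary allylic alcohol gives a good π-allyl-nickel precursor without touching the alkenes.

**Step 8**
Reactants: 4 (second portion)
Product: 9 (drimane-8α,11-diol)
Conditions: NaBH4, MeOH, 0 °C
Reagents that add atoms: none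
Why: Chemoselective aldehyde reduction; C9 is no longer α to a carbonyl afterwards, so its configuration is fixed.

**Step 9**
Reactants: 9
Product: 10 (11-iodo-drimane-8α-ol)
Conditions: PPh3, I2, imidazole, CH2Cl2, 0 → 40 °C
Reagents that add atoms: iodine, II (adds I)
Why: Appel iodination is selective for the primary alcohol over the tertiary one; the reaction is a C–O substitution at CH2 with no stereochemical consequence.

**Step 10**
Reactants: 8 (allylic carbonate), 10 (primary iodide)
Product: 11 ambrein
Conditions: NiCl2·DME (10 mol %), dtbbpy (12 mol %), Ir[dF(CF3)ppy]2(dtbbpy)PF6 (1 mol %), (Me3Si)3SiH (1.5 equiv), 2,6-lutidine (2 equiv), DME, blue LEDs, 25 °C, 24 h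
Reagents that add atoms: none
Why: Silyl-radical iodine-atom abstraction gives the primary alkyl radical, which is captured by the Ni-π-allyl species from 8 and undergoes C(sp3)–C(sp3) reductive elimination at the unhindered allyl terminus (Ni/photoredox cross-electrophile allylation); the E-alkene and all stereocentres are retained and the free tertiary OH is tolerated.

---

**Compound list**

| # | Name | SMILES | Role |
|---|---|---|---|
| 1 | (+)-sclareolide | O=C1C[C@@H]2[C@@]3(C)CCCC(C)(C)[C@@H]3CC[C@@]2(C)O1 | starting material |
| 2 | 11-hydroxysclareolide (C11 epimers) | O=C1C(O)[C@@H]2[C@@]3(C)CCCC(C)(C)[C@@H]3CC[C@@]2(C)O1 | intermediate |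
| 3 | 1-(1,2-dihydroxyethyl)-2,5,5,8a-tetramethyldecahydronaphthalen-2-ol (8α,11,12-triol) | OCC(O)[C@@H]1[C@@]2(C)CCCC(C)(C)[C@@H]2CC[C@@]1(C)O | intermediate |
| 4 | 8α-hydroxydrimane-11-al | O=C[C@@H]1[C@@]2(C)CCCC(C)(C)[C@@H]2CC[C@@]1(C)O | intermediate |
| 5 | 5-[(1S)-2,2-dimethyl-6-methylenecyclohexyl]-3-hydroxy-3-methylpentanal | C=C1CCCC(C)(C)[C@@H]1CC[C@@](C)(O)CC=O | intermediate |
| 6 | (2E)-5-[(1S)-2,2-dimethyl-6-methylenecyclohexyl]-3-methylpent-2-enal (γ-monocyclofarnesal) | C=C1CCCC(C)(C)[C@@H]1CC/C(C)=C/C=O | intermediate |
| 7 | (2E)-5-[(1S)-2,2-dimethyl-6-methylenecyclohexyl]-3-methylpent-2-en-1-ol | C=C1CCCC(C)(C)[C@@H]1CC/C(C)=C/CO | intermediate |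
| 8 | methyl carbonate of 7 | C=C1CCCC(C)(C)[C@@H]1CC/C(C)=C/COC(=O)OC | intermediate |
| 9 | drimane-8α,11-diol | OC[C@@H]1[C@@]2(C)CCCC(C)(C)[C@@H]2CC[C@@]1(C)O | intermediate |
| 10 | 11-iodo-drimane-8α-ol | IC[C@@H]1[C@@]2(C)CCCC(C)(C)[C@@H]2CC[C@@]1(C)O | intermediate |
| 11 | ambrein | C=C1CCCC(C)(C)[C@@H]1CC/C(C)=C/CC[C@@H]1[C@@]2(C)CCCC(C)(C)[C@@H]2CC[C@@]1(C)O | target |

**Total steps:** 10. **Longest linear sequence:** 8 (1 → 2 → 3 → 4 → 5 → 6 → 7 → 8 + 10 → 11).

**Three steps most likely to fail**
1. **Step 4 (proposed new Norrish II ring-B opening).** Competing Norrish I decarbonylation, Yang cyclobutanol formation, γ-H abstraction from C1 (giving an endocyclic alkene), and secondary photolysis of aldehyde 5 can all lower the yield.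
   - Fallback: make racemic γ-monocyclofarnesol by known cationic monocyclisation of farnesyl derivatives, resolve it by lipase-catalysed acetylation to the (S)-alcohol 7, and rejoin the route at step 7.
2. **Step 10 (photochemical Ni coupling of a hindered neopentyl-like iodide).** Risks are branched (γ) allylation, homocoupling and β-scission.
   - Fallback: protect the 8-OH of 10 as its TMS ether, make the Grignard reagent, couple with 8 using Li2CuCl4 (SN2 allylic substitution), then remove the TMS group with K2CO3/MeOH.
3. **Step 5 (E/Z ratio and exocyclic-alkene integrity).**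
   - Fallback: treat 5 with KOH/MeOH to undergo retro-aldol to the (S)-methyl ketone 4-(2,2-dimethyl-6-methylenecyclohexyl)butan-2-one plus acetaldehyde, then do an E-selective HWE reaction (triethyl phosphonoacetate, NaH) and DIBAL reduction to give 7.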